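**Retrosynthetic overview**

1. Ring B is closed last: C2=C3 by intramolecular Knoevenagel condensation of a 1,5-diketo ester, which comes from Claisen addition of methyl acetate enolate to a δ-lactone. The lactone's C3 carbinol centre (sp2 in the target) relays the absolute configuration.
2. Ring A with its four stereocentres comes from methanolytic retro-Claisen opening of a 7-oxonorbornene. This is the endo Diels–Alder adduct of (6R)-6-hexadecyl-5,6-dihydro-2H-pyran-2-one and 2-carbomethoxy-4-hexadecylcyclopentadienone, a locked s-cis stand-in for the unreactive (2Z,4E)-3-hexadecylmuconate.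
3. Key bond C6–C7: the cyclopentadienone precursor is built by conjugate addition of a zinc homoenolate (β-zincio ester) to methyl propiolate followed by Dieckmann closure, which joins two ester β-carbons.
4. The homoenolate comes from octadec-1-ene (cross-metathesis, hydroiodination, zinc insertion); the lactone from heptadecanal (Keck allylation, acryloylation, ring-closing metathesis).
5. Ring order: transient cyclopentenone/cyclopentadienone → ring A (fused to the lactone) → ring B.

Assumption: locants follow the naphthalene numbering of the target (C1 ketone, C2/C5/C8 esters, C3/C6 hexadecyl, C4a/C8a ring fusion); heptadecanal and octadec-1-ene are bought.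

**Route**

Step 1
Reactants: 1 heptadecanal
Product: 2 (4R)-icos-1-en-4-ol
Conditions: (S)-BINOL (10 mol%), Ti(OiPr)4 (10 mol%), 4 Å MS, allylSnBu3, CH2Cl2, −20 °C; then H2O
Reagents that add atoms: allyltributylstannane, C=CC[Sn](CCCC)(CCCC)CCCC
Why: Keck asymmetric allylation, in which the (S)-BINOL–titanium Lewis acid directs allyl transfer to the Si face of the aliphatic aldehyde and so sets the (R)-carbinol that later controls the absolute configuration of ring A.

Step 2
Reactants: 2 (4R)-icos-1-en-4-ol
Product: 3 (4R)-icos-1-en-4-yl prop-2-enoate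
Conditions: acryloyl chloride, Et3N, DMAP (cat.), CH2Cl2, 0 °C
Reagents that add atoms: acryloyl chloride, C=CC(=O)Cl
Why: DMAP-catalysed O-acylation of a secondary alcohol by an acid chloride, which does not touch the stereocentre.

Step 3
Reactants: 3 (4R)-icos-1-en-4-yl prop-2-enoate
Product: 4 (6R)-6-hexadecyl-5,6-dihydro-2H-pyran-2-one
Conditions: second-generation Grubbs catalyst RuCl2(=CHPh)(PCy3)(H2IMes) (3 mol%), CH2Cl2 (5 mM), 40 °C
Reagents that add atoms: none
Why: Ring-closing metathesis of the acrylate and the terminal alkene, driven by loss of ethylene, gives the α,β-unsaturated δ-lactone with the (R)-centre intact.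

Step 4
Reactants: 5 octadec-1-ene
Product: 6 methyl (2E)-nonadec-2-enoate
Conditions: methyl acrylate (3 equiv), second-generation Grubbs catalyst RuCl2(=CHPh)(PCy3)(H2IMes) (2 mol%), CH2Cl2, 40 °C
Reagents that add atoms: methyl acrylate, C=CC(=O)OC
Why: Olefin cross-metathesis of a terminal alkene with an electron-poor acrylate is selective for the E-configured cross product.

Step 5
Reactants: 6 methyl (2E)-nonadec-2-enoate
Product: 7 racemic methyl 3-iodononadecanoate
Conditions: NaI, Me3SiCl, H2O (0.5 equiv), MeCN, 0 °C → rt
Reagents that add atoms: sodium iodide, [Na+].[I-]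
Why: Conjugate (Michael-type) hydroiodination by HI generated in situ places iodide on the β-carbon; the new centre is racemic, which does not matter because it becomes sp2 in step 7.

Step 6
Reactants: 7 racemic methyl 3-iodononadecanoate
Product: 10 racemic methyl 3-hexadecyl-5-oxocyclopent-1-ene-1-carboxylate, via zinc homoenolate 8 (not isolated), via alkenylzinc adduct 9 (not isolated)
Conditions: Zn dust (activated with BrCH2CH2Br/Me3SiCl), THF, 35 °C; then CuBr·SMe2 (10 mol%), HMPA, methyl propiolate, THF, −40 °C → rt; dilute HCl work-up; used directly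
Reagents that add atoms: methyl propiolate, C#CC(=O)OC
Why: Zinc insertion gives a chelate-stabilised secondary zinc homoenolate whose β-carbon adds syn, under copper catalysis, to the β-carbon of methyl propiolate, and the resulting α-metallo acrylate acylates itself on the homoenolate ester (Crimmins-type homoenolate conjugate addition–Dieckmann [3+2] annulation), so the new bond (C6–C7 of the target) joins two carbons that are each the electrophilic β-carbon of an ester, while the racemic ring centre is erased in step 7.

Step 7
Reactants: 10 racemic methyl 3-hexadecyl-5-oxocyclopent-1-ene-1-carboxylate; 4 (6R)-6-hexadecyl-5,6-dihydro-2H-pyran-2-one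
Product: 14 dimethyl (3R,4aR,5S,8R,8aS)-3,6-dihexadecyl-1-oxo-3,4,4a,5,8,8a-hexahydro-1H-isochromene-5,8-dicarboxylate, via allylic bromide 11 (not isolated), via cyclopentadienone 12 (not isolated), via Diels–Alder adduct 13 (not isolated)
Conditions: NBS, AIBN (cat.), PhCF3, 80 °C; then 4 (3 equiv, excess recovered), Et3N, CH2Cl2, −20 °C → rt; then MeOH, K2CO3 (cat.), 0 °C, short contact, AcOH quench
Reagents that add atoms: methanol, CO
Why: Proposed new method: Wohl–Ziegler bromination at the tertiary allylic position and E1cB loss of HBr give a cyclopentadienone that acts as a locked s-cis equivalent of the unreactive (2Z,4E)-muconate and is trapped by excess lactone 4 in an endo Diels–Alder reaction on the lactone face anti to the C6 hexadecyl group, with the ester-bearing diene terminus bonding to the lactone α-carbon (ortho/para rule), which sets C4a and C8a cis and fixes their absolute configuration; methoxide then opens the strained bridging β-keto ester by retro-Claisen toward the ester-stabilised bridgehead, leaving the new CO2Me at C5 anti to the lactone, and the C8 dienolate is protonated at its α-carbon from the exo face vacated by the bridge (the axial lactone acyl at C8a, held there by A(1,3) strain, blocks the other face); the closest known reactions are the endo dimerisation and cross-cycloadditions of transient cyclopentadienones and the alkoxide ring-opening of 7-oxonorbornene β-keto esters.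

Step 8
Reactants: 14 dimethyl (3R,4aR,5S,8R,8aS)-3,6-dihexadecyl-1-oxo-3,4,4a,5,8,8a-hexahydro-1H-isochromene-5,8-dicarboxylate
Product: 15 dimethyl (1S,4R,5S,6R)-2-hexadecyl-6-[(2R)-2-hydroxyoctadecyl]-5-(3-methoxy-3-oxopropanoyl)cyclohex-2-ene-1,4-dicarboxylate (open-chain form of its cyclic hemiketal)
Conditions: MeOAc, LiN(SiMe3)2, THF, −78 °C; then 14, −78 °C; AcOH quench
Reagents that add atoms: methyl acetate, CC(=O)OC
Why: Crossed Claisen-type addition of the lithium enolate of methyl acetate to the lactone carbonyl, the most electrophilic ester present, stops at the mono-adduct because the lithium hemiketalate is stable at −78 °C, and the hindered tertiary α-hydrogens of ring A are not removed at this temperature.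

Step 9
Reactants: 15 dimethyl (1S,4R,5S,6R)-2-hexadecyl-6-[(2R)-2-hydroxyoctadecyl]-5-(3-methoxy-3-oxopropanoyl)cyclohex-2-ene-1,4-dicarboxylate
Product: 17 trimethyl (4aR,5S,8R,8aS)-3,6-dihexadecyl-1-oxo-1,4,4a,5,8,8a-hexahydronaphthalene-2,5,8-tricarboxylate, via diketo ester 16 (not isolated)
Conditions: Dess–Martin periodinane, CH2Cl2, 0 °C → rt; then piperidine (20 mol%), AcOH (20 mol%), 4 Å MS, rt
Reagents that add atoms: none
Why: Dess–Martin oxidation of the secondary alcohol (through the open-chain tautomer) gives the 1,5-diketone, whose β-keto ester methylene condenses with the new ketone (intramolecular Knoevenagel condensation) to close ring B and turn the relay centre into the sp2 carbon C3, while the buffered amine conditions are chosen to leave the base-sensitive C8a–H (cis ring fusion) untouched.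

**Compound list**

1 | heptadecanal | CCCCCCCCCCCCCCCCC=O | starting material
2 | (4R)-icos-1-en-4-ol | CCCCCCCCCCCCCCCC[C@@H](O)CC=C | intermediate
3 | (4R)-icos-1-en-4-yl prop-2-enoate | CCCCCCCCCCCCCCCC[C@@H](OC(=O)C=C)CC=C | intermediate
4 | (6R)-6-hexadecyl-5,6-dihydro-2H-pyran-2-one | CCCCCCCCCCCCCCCC[C@@H]1CC=CC(=O)O1 | intermediate
5 | octadec-1-ene | CCCCCCCCCCCCCCCCC=C | starting material
6 | methyl (2E)-nonadec-2-enoate | CCCCCCCCCCCCCCCC/C=C/C(=O)OC | intermediate
7 | methyl 3-iodononadecanoate (racemic) | CCCCCCCCCCCCCCCCC(I)CC(=O)OC | intermediate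
8 | methyl 3-(iodozincio)nonadecanoate (zinc homoenolate) | CCCCCCCCCCCCCCCCC([Zn]I)CC(=O)OC | intermediate
9 | dimethyl (2Z)-4-hexadecyl-2-(iodozincio)hex-2-enedioate (alkenylzinc adduct) | COC(=O)/C([Zn]I)=C/C(CCCCCCCCCCCCCCCC)CC(=O)OC | intermediate
10 | methyl 3-hexadecyl-5-oxocyclopent-1-ene-1-carboxylate (racemic) | COC(=O)C1=CC(CCCCCCCCCCCCCCCC)CC1=O | intermediate
11 | methyl 3-bromo-3-hexadecyl-5-oxocyclopent-1-ene-1-carboxylate (racemic) | COC(=O)C1=CC(Br)(CCCCCCCCCCCCCCCC)CC1=O | intermediate
12 | methyl 3-hexadecyl-5-oxocyclopenta-1,3-diene-1-carboxylate | COC(=O)C1=CC(CCCCCCCCCCCCCCCC)=CC1=O | intermediate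
13 | methyl 3,6-dihexadecyl-1,9-dioxo-3,4,4a,5,8,8a-hexahydro-1H-5,8-methanoisochromene-8-carboxylate (endo adduct: C9 ketone bridge anti to the lactone ring, (3R)-hexadecyl anti to the norbornene) | CCCCCCCCCCCCCCCCC1=C[C@@]3(C(=O)OC)[C@H]2C(=O)O[C@H](CCCCCCCCCCCCCCCC)C[C@H]2[C@@H]1C3=O | intermediate
14 | dimethyl (3R,4aR,5S,8R,8aS)-3,6-dihexadecyl-1-oxo-3,4,4a,5,8,8a-hexahydro-1H-isochromene-5,8-dicarboxylate | CCCCCCCCCCCCCCCCC1=C[C@@H](C(=O)OC)[C@H]2C(=O)O[C@H](CCCCCCCCCCCCCCCC)C[C@H]2[C@@H]1C(=O)OC | intermediate
15 | dimethyl (1S,4R,5S,6R)-2-hexadecyl-6-[(2R)-2-hydroxyoctadecyl]-5-(3-methoxy-3-oxopropanoyl)cyclohex-2-ene-1,4-dicarboxylate | CCCCCCCCCCCCCCCCC1=C[C@@H](C(=O)OC)[C@@H](C(=O)CC(=O)OC)[C@@H](C[C@H](O)CCCCCCCCCCCCCCCC)[C@@H]1C(=O)OC | intermediate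
16 | dimethyl (1S,4R,5S,6R)-2-hexadecyl-5-(3-methoxy-3-oxopropanoyl)-6-(2-oxooctadecyl)cyclohex-2-ene-1,4-dicarboxylate | CCCCCCCCCCCCCCCCC1=C[C@@H](C(=O)OC)[C@@H](C(=O)CC(=O)OC)[C@@H](CC(=O)CCCCCCCCCCCCCCCC)[C@@H]1C(=O)OC | intermediate
17 | trimethyl (4aR,5S,8R,8aS)-3,6-dihexadecyl-1-oxo-1,4,4a,5,8,8a-hexahydronaphthalene-2,5,8-tricarboxylate (CNP0149813.1) | CCCCCCCCCCCCCCCCC1=C[C@@H](C(=O)OC)[C@H]2C(=O)C(C(=O)OC)=C(CCCCCCCCCCCCCCCC)C[C@H]2[C@@H]1C(=O)OC | target

**Step count and risks**

Total step count: 9. Longest linear sequence: 6 steps (steps 4 to 9, from octadec-1-ene 5).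

The three steps most likely to fail:

Step 6. The secondary zinc homoenolate has not been paired with propiolate before, and the product 10 is a β-unsubstituted 2-acyl acrylate that can take up a second homoenolate; ring closure may also lag behind protonation. The fallback sets out from 7 and comes back at 10. Iodine-atom-transfer radical addition of 7 to methyl propiolate (BEt3, air, benzene, rt) gives dimethyl 4-hexadecyl-2-iodohex-2-enedioate F1. Iodine–magnesium exchange (iPrMgCl·LiCl, THF, −40 °C → 0 °C) then generates the α-magnesio acrylate, which closes onto the saturated ester to give 10.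

Step 7. The cyclopentadienone 12 may dimerise faster than lactone 4 traps it, and the radical bromination and the facial and endo selectivities are unproven on this substrate. The fallback sets out from 10 and comes back at 12, from where 13 and 14 follow as before. DBU (cat.) moves the double bond to give the stable β-keto ester methyl 4-hexadecyl-2-oxocyclopent-3-ene-1-carboxylate F2. PhSeCl/pyridine converts it into the isolable selenide methyl 4-hexadecyl-2-oxo-1-(phenylselanyl)cyclopent-3-ene-1-carboxylate F3. H2O2 at 0 °C in the presence of 4 then releases 12 slowly by selenoxide syn-elimination under neutral conditions.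

Step 8. The ester enolate may deprotonate C4a/C5/C8-type α-hydrogens or attack a methyl ester instead of the lactone, and the hemiketal form of 15 may resist the following oxidation. The fallback sets out from 14 and comes back at 15. iBu2AlH (1.05 equiv, toluene, −78 °C) reduces the lactone to the lactol dimethyl (3R,4aR,5S,8R,8aS)-3,6-dihexadecyl-1-hydroxy-3,4,4a,5,8,8a-hexahydro-1H-isochromene-5,8-dicarboxylate F4. Its open hydroxy-aldehyde form is homologated with methyl diazoacetate and SnCl2 (Roskamp reaction) directly to the β-keto ester 15 without any strong base.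

**Further compounds**

F1 | step 6 | dimethyl 4-hexadecyl-2-iodohex-2-enedioate | COC(=O)C(I)=CC(CCCCCCCCCCCCCCCC)CC(=O)OC
F2 | step 7 | methyl 4-hexadecyl-2-oxocyclopent-3-ene-1-carboxylate | COC(=O)C1CC(CCCCCCCCCCCCCCCC)=CC1=O
F3 | step 7 | methyl 4-hexadecyl-2-oxo-1-(phenylselanyl)cyclopent-3-ene-1-carboxylate | COC(=O)C1([Se]c2ccccc2)CC(CCCCCCCCCCCCCCCC)=CC1=O
F4 | step 8 | dimethyl (3R,4aR,5S,8R,8aS)-3,6-dihexadecyl-1-hydroxy-3,4,4a,5,8,8a-hexahydro-1H-isochromene-5,8-dicarboxylate | CCCCCCCCCCCCCCCCC1=C[C@@H](C(=O)OC)[C@H]2C(O)O[C@H](CCCCCCCCCCCCCCCC)C[C@H]2[C@@H]1C(=O)OC
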